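I decided to reckon the end state first and the speed afterwards, with fractions of the charge as my unit.

| flask | substrate | remark | time |
|---|---|---|---|
| north-west | 0.65 M | run made earlier |  |
| south-east | 0.98 M | run made earlier |  |
| flask | 1.3 M |  | 40 h |

- north-west (time / h: substrate / %, target / %, intermediate A / %): 3.00: 27.6, 2.3, 52.3; 8.00: 24.1, 3.4, 46.2; 15.0: 23.3, 3.5, 45.1; 25.0: 22.9, 3.1, 45.3
- south-east (time / h: substrate / %, target / %, intermediate A / %): 6.00: 24.5, 3.2, 48.0; 12.0: 24.2, 3.0, 45.9; 20.0: 23.7, 2.7, 45.0; 25.0: 23.1, 2.9, 45.2

(each reading ± 0.5 percentage points)

1. the state of affairs at 40 h: stopped, and by what, or still going (all of the substrate has reacted / it is still moving / forward and back rates have come level)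
2. share of the substrate used up at 40 h
3. target at 40 h, in percent of the substrate charged
4. intermediate A at 40 h, in percent of the substrate charged
5. amount of target if the flask were left three thousand times as long, in percent of the substrate charged

- what was read earlier has a scatter of 0.5 percentage points, one standard deviation
- what has gone from substrate into another species counts as reacted, even if it can come back
- the reaction counts as stopped when no species that holds the substrate changes by six tenths of a point or more over the second half of the time

1. At 25.0 h the north-west run held 22.9% of its charge as substrate and the south-east run 23.1%. These agree within the scatter despite different charges, so I took the steps as first order and carried the fractions over to the flask at 1.3 M.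

2. I defined the balance ratio as intermediate A held per unit of substrate. The last 4 readings of each kind, from 15.0 h on, gave 1.94. The north-west run already read 1.89 at 3.00 h, so I treated the pair as a pre-equilibrium.

3. Substrate plus intermediate A, the pool, rested at 0.684. Dividing by one plus the ratio left substrate at 0.233, so conversion was 0.767 and intermediate A 0.452. Late target readings averaged 0.0305, and unseen species held 0.285.

4. The pool's excess over rest shrank between 3.00 h and 8.00 h in the north-west run, which read as a half-life of 1.92 h. By 20.0 h the excess would be 0.025 percentage points, under the stopping margin. With substrate resting well above zero, I expected level forward and back rates.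

5. The weak link was that half-life, which assumes a single phase. A slower phase would show as a late fall of the pool. Between the two latest readings of each run the pool fell by 0.3 points on average, with a scatter of 0.71 points on that average, so none was visible. I kept target at 0.0305 for the long flask too.

The forecast said forward and back rates have come level, with conversion 77.0%, target 3.00%, intermediate A 45.2% and long-time target 3.00%: “Substrate stalls at 23%, not zero, so this is equilibrium”.

The flask gave forward and back rates have come level, with conversion 76.3%, target 3.19%, intermediate A 45.5% and long-time target 3.19%.

    substrate ⇌ intermediate A (K = 1.92, k = 0.771 min⁻¹)
    substrate ⇌ intermediate B (K = 1.12, k = 0.00538 min⁻¹)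
    intermediate B ⇌ target (K = 0.120, k = 0.0739 min⁻¹)
    target ⇌ isomer of the product (K = 0.335, k = 0.0683 min⁻¹)

The balance ratio on the flask's remaining substrate, 23.7%, gives intermediate A of 0.460 of the charge, against the flask's 45.5%. Target stays this small because of the reverse step from target to intermediate B: the run without that step holds 73.7% of target at 40 h, against 3.19% with it.

For the neighbour flask at 0.52 M, the balance ratio on my resting substrate gives intermediate A of 0.452. The computed neighbour flask holds 45.5%, on 23.7% of substrate.

The numbers in the tables are calculated for an exercise.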